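**Plan**

Rings: A = outer O-linked ring, B = inner ring of each arm, D = C-linked ring, C = hub, E = chlorinated ring. Hub ring C carries the two identical arm oxygens on C1 and C5, the ring E oxygen on C6 between them and a hydroxyl on C3 para to C6. This is the oxygen pattern of a reduced 2,6-dioxygenated 1,4-benzoquinone, so a 2,6-dihaloquinone can act as the hub.
Retrosynthetic cuts, last bond first: the eighteen O–CH3 bonds, the C3 O–Si bond, the C6(ring C)–O–ring E aryl ether bond, then both ring C C1–O and C5–O bonds at once at the quinone level. Within each arm: the O–benzyl bond, the B–D biaryl C–C bond and the B–O–A ether bond.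
Forward: no ring is built, as all seven benzene rings are bought. A ring B iodide is joined to ring A through oxygen, then to ring D through carbon, and debenzylated to the arm phenol. Two arm phenols are joined to the quinone hub, the quinone is reduced, the C3 hydroxyl is silylated, ring E is attached to the C6 oxygen, and the silyl and methyl groups are removed.
Stereochemistry: the target has no stereocentre, and rings D are symmetric about the biaryl bonds, so no stereogenic axis arises and nothing has to be controlled.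

Key step: step 7

Remark: the target SMILES carries no stereodescriptor and is treated as achiral.
Abbreviation in names: Arm-oxy = 2,6-dimethoxy-3-(2,4,6-trimethoxyphenyl)-4-(2,4,6-trimethoxyphenoxy)phenoxy.

**Route**

Step 1
Reactants: 1 2,6-dimethoxyphenol
Product: 2 4-iodo-2,6-dimethoxyphenol
Conditions: I2, KI, NaHCO3, THF/H2O, 0 °C to rt
Reagents that add atoms: iodine, II
Why: Electrophilic aromatic iodination of the phenoxide, which directs iodine to the only open position para to oxygen because both ortho positions carry methoxy groups.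

Step 2
Reactants: 2 4-iodo-2,6-dimethoxyphenol
Product: 3 2-(benzyloxy)-5-iodo-1,3-dimethoxybenzene
Conditions: BnBr, K2CO3, DMF, rt
Reagents that add atoms: benzyl bromide, BrCc1ccccc1
Why: Williamson ether synthesis gives a benzyl ether that keeps the future hub-side oxygen distinct from all methyl ethers and can later be removed without touching them.

Step 3
Reactants: 3 2-(benzyloxy)-5-iodo-1,3-dimethoxybenzene
Product: 4 2-(benzyloxy)-4-bromo-5-iodo-1,3-dimethoxybenzene
Conditions: NBS (1.0 equiv), MeCN, 0 °C to rt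
Reagents that add atoms: N-bromosuccinimide, O=C1CCC(=O)N1Br
Why: Electrophilic aromatic bromination goes to C4, which is ortho to one methoxy group and para to the other; C4 and C6 are equivalent, and one equivalent of reagent should stop at the monobromide.

Step 4
Reactants: 4 2-(benzyloxy)-4-bromo-5-iodo-1,3-dimethoxybenzene; 5 2,4,6-trimethoxyphenol
Product: 6 2-(benzyloxy)-4-bromo-1,3-dimethoxy-5-(2,4,6-trimethoxyphenoxy)benzene
Conditions: CuI (10 mol %), picolinic acid (20 mol %), K3PO4, DMSO, 80 °C, argon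
Reagents that add atoms: none
Why: Ullmann-type copper-catalysed diaryl ether synthesis with a picolinic acid ligand, which accepts 2,6-disubstituted phenols; the C–I bond is more reactive and has only one ortho substituent, so it should couple while the doubly flanked C–Br bond is kept.

Step 5
Reactants: 6 2-(benzyloxy)-4-bromo-1,3-dimethoxy-5-(2,4,6-trimethoxyphenoxy)benzene; 7 (2,4,6-trimethoxyphenyl)boronic acid
Product: 8 2-(benzyloxy)-1,3-dimethoxy-4-(2,4,6-trimethoxyphenyl)-5-(2,4,6-trimethoxyphenoxy)benzene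
Conditions: 7 (2.5 equiv), Pd(OAc)2 (5 mol %), SPhos (10 mol %), K3PO4, toluene/H2O, 100 °C
Reagents that add atoms: none
Why: Suzuki–Miyaura coupling with a dialkylbiarylphosphine ligand, the catalyst class established for tetra-ortho-substituted biaryls; the boronic acid is used in excess to offset protodeboronation.

Step 6
Reactants: 8 2-(benzyloxy)-1,3-dimethoxy-4-(2,4,6-trimethoxyphenyl)-5-(2,4,6-trimethoxyphenoxy)benzene
Product: 9 2,6-dimethoxy-3-(2,4,6-trimethoxyphenyl)-4-(2,4,6-trimethoxyphenoxy)phenol (arm phenol)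
Conditions: H2 (1 atm), 10% Pd/C, EtOAc/MeOH, rt
Reagents that add atoms: none
Why: Hydrogenolysis of the benzyl ether over palladium on carbon frees only the central hydroxyl, since methyl aryl ethers and diaryl ethers are inert and no halogen remains.

Step 7
Reactants: 9 2,6-dimethoxy-3-(2,4,6-trimethoxyphenyl)-4-(2,4,6-trimethoxyphenoxy)phenol (2 equiv); 10 2,6-dichloro-1,4-benzoquinone
Product: 13 2,6-bis(Arm-oxy)-1,4-benzoquinone, via potassium aryloxide 11 (not isolated), via chloro(aryloxy)quinone 12 (not isolated)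
Conditions: KH (1.0 equiv per 9), THF, 0 °C; then 10 (0.5 equiv), −78 °C to 0 °C, argon
Reagents that add atoms: none
Why: Aryloxide 11 adds through oxygen to a chlorine-bearing carbon of 10 (C2, then C6), the position vinylogous to the C4 carbonyl, and the enolate formed restores the quinone by expelling chloride, first to 12 and then to 13. The closest known reaction type is nucleophilic vinylic substitution (addition–elimination) of chloride in chloranil and 2,3-dichloro-1,4-naphthoquinone by aryloxides. No ring closes and no stereocentre forms; the two new bonds are the ring C C1–O and C5–O bonds. The step needs O-attack over C-attack, which is secured because both ortho positions of 11 carry methoxy groups and the para position carries the ring A oxygen. It also needs substitution at C–Cl over conjugate addition at C3/C5–H and over electron transfer: with a fully preformed salt in aprotic THF at low temperature an adduct at C–H has no proton shuttle for tautomerisation and can only revert, whereas the adduct at C–Cl collapses irreversibly, and in 12 the first aryloxy group makes its neighbouring C–H carbon electron-rich so that the second aryloxide is steered to the remaining C–Cl. Because both arms are identical, neither the order of the two substitutions nor any aryloxide exchange changes the product.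

Step 8
Reactants: 13 2,6-bis(Arm-oxy)-1,4-benzoquinone
Product: 14 2,6-bis(Arm-oxy)benzene-1,4-diol
Conditions: Na2S2O4, THF/H2O (degassed), rt
Reagents that add atoms: none
Why: Dithionite reduction of a quinone to its hydroquinone is a two-electron reduction that leaves ethers untouched.

Step 9
Reactants: 14 2,6-bis(Arm-oxy)benzene-1,4-diol
Product: 15 2,6-bis(Arm-oxy)-4-[(triisopropylsilyl)oxy]phenol
Conditions: TIPSCl (1.05 equiv), imidazole, DMF, 0 °C, argon
Reagents that add atoms: chlorotriisopropylsilane, CC(C)[Si](Cl)(C(C)C)C(C)C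
Why: Sterically controlled silylation: the C4 hydroxyl has two ortho hydrogens whereas the C1 hydroxyl lies between two 2,6-disubstituted aryloxy groups, so the bulky silyl chloride should react at C4 only.

Step 10
Reactants: 16 2-chloro-1,3-dimethoxybenzene
Product: 18 (4-chloro-3,5-dimethoxyphenyl)boronic acid, via pinacol boronate 17 (not isolated)
Conditions: [Ir(OMe)(cod)]2 (1.5 mol %), 4,4′-di-tert-butyl-2,2′-bipyridine (3 mol %), B2pin2, THF, 80 °C; then NaIO4, aq. HCl, THF/H2O, rt
Reagents that add atoms: bis(pinacolato)diboron, CC1(C)OB(OC1(C)C)B1OC(C)(C)C(C)(C)O1; water, O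
Why: Iridium-catalysed C–H borylation is sterically controlled and takes the only C–H without an ortho substituent (C5, para to chlorine); periodate then cleaves the pinacol ester oxidatively to the free boronic acid in the same flask.

Step 11
Reactants: 15 2,6-bis(Arm-oxy)-4-[(triisopropylsilyl)oxy]phenol; 18 (4-chloro-3,5-dimethoxyphenyl)boronic acid
Product: 19 [3,5-bis(Arm-oxy)-4-(4-chloro-3,5-dimethoxyphenoxy)phenoxy]triisopropylsilane
Conditions: 18 (3 equiv), Cu(OAc)2 (2 equiv), pyridine, 4 Å molecular sieves, CH2Cl2, dry air, rt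
Reagents that add atoms: none
Why: Chan–Lam coupling: the unhindered boronic acid transmetalates to divalent copper and the C–O bond forms at room temperature under conditions too mild to cleave the silyl ether or to engage the aryl chloride.

Step 12
Reactants: 19 [3,5-bis(Arm-oxy)-4-(4-chloro-3,5-dimethoxyphenoxy)phenoxy]triisopropylsilane
Product: 20 3,5-bis(Arm-oxy)-4-(4-chloro-3,5-dimethoxyphenoxy)phenol
Conditions: TBAF, AcOH, THF, 0 °C
Reagents that add atoms: none
Why: Fluoride-induced cleavage of the aryl silyl ether, driven by Si–F bond formation and buffered with acetic acid so that the electron-rich phenoxide is not left as the free anion.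

Step 13
Reactants: 20 3,5-bis(Arm-oxy)-4-(4-chloro-3,5-dimethoxyphenoxy)phenol
Product: 21 3,5-bis[2,6-dihydroxy-3-(2,4,6-trihydroxyphenyl)-4-(2,4,6-trihydroxyphenoxy)phenoxy]-4-(4-chloro-3,5-dihydroxyphenoxy)phenol (CNP0275555.0)
Conditions: BBr3 (large excess), CH2Cl2, −78 °C to rt; then H2O, 0 °C, argon
Reagents that add atoms: none
Why: Lewis acid ether cleavage: BBr3 coordinates each methoxy oxygen and bromide removes the methyl group as bromomethane, whereas diaryl ether oxygens (no sp3 carbon) and the aryl chloride do not react, and hydrolysis of the aryl borates should release all eighteen new hydroxyls.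

**Compound list**

1 | 2,6-dimethoxyphenol | COc1cccc(OC)c1O | starting material
2 | 4-iodo-2,6-dimethoxyphenol | COc1cc(I)cc(OC)c1O | intermediate
3 | 2-(benzyloxy)-5-iodo-1,3-dimethoxybenzene | COc1cc(I)cc(OC)c1OCc1ccccc1 | intermediate
4 | 2-(benzyloxy)-4-bromo-5-iodo-1,3-dimethoxybenzene | COc1cc(I)c(Br)c(OC)c1OCc1ccccc1 | intermediate
5 | 2,4,6-trimethoxyphenol | COc1cc(OC)c(O)c(OC)c1 | starting material
6 | 2-(benzyloxy)-4-bromo-1,3-dimethoxy-5-(2,4,6-trimethoxyphenoxy)benzene | COc1cc(Oc2c(OC)cc(OC)cc2OC)c(Br)c(OC)c1OCc1ccccc1 | intermediate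
7 | (2,4,6-trimethoxyphenyl)boronic acid | COc1cc(OC)c(B(O)O)c(OC)c1 | starting material
8 | 2-(benzyloxy)-1,3-dimethoxy-4-(2,4,6-trimethoxyphenyl)-5-(2,4,6-trimethoxyphenoxy)benzene | COc1cc(Oc2c(OC)cc(OC)cc2OC)c(-c2c(OC)cc(OC)cc2OC)c(OC)c1OCc1ccccc1 | intermediate
9 | 2,6-dimethoxy-3-(2,4,6-trimethoxyphenyl)-4-(2,4,6-trimethoxyphenoxy)phenol (arm phenol) | Oc1c(OC)cc(Oc2c(OC)cc(OC)cc2OC)c(-c2c(OC)cc(OC)cc2OC)c1OC | intermediate
10 | 2,6-dichloro-1,4-benzoquinone | O=C1C=C(Cl)C(=O)C(Cl)=C1 | starting material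
11 | potassium 2,6-dimethoxy-3-(2,4,6-trimethoxyphenyl)-4-(2,4,6-trimethoxyphenoxy)phenolate | [K+].[O-]c1c(OC)cc(Oc2c(OC)cc(OC)cc2OC)c(-c2c(OC)cc(OC)cc2OC)c1OC | intermediate
12 | 2-chloro-6-(Arm-oxy)-1,4-benzoquinone | O=C1C=C(Cl)C(=O)C(Oc2c(OC)cc(Oc3c(OC)cc(OC)cc3OC)c(-c3c(OC)cc(OC)cc3OC)c2OC)=C1 | intermediate
13 | 2,6-bis(Arm-oxy)-1,4-benzoquinone | O=C1C=C(Oc2c(OC)cc(Oc3c(OC)cc(OC)cc3OC)c(-c3c(OC)cc(OC)cc3OC)c2OC)C(=O)C(Oc2c(OC)cc(Oc3c(OC)cc(OC)cc3OC)c(-c3c(OC)cc(OC)cc3OC)c2OC)=C1 | intermediate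
14 | 2,6-bis(Arm-oxy)benzene-1,4-diol | Oc1cc(Oc2c(OC)cc(Oc3c(OC)cc(OC)cc3OC)c(-c3c(OC)cc(OC)cc3OC)c2OC)c(O)c(Oc2c(OC)cc(Oc3c(OC)cc(OC)cc3OC)c(-c3c(OC)cc(OC)cc3OC)c2OC)c1 | intermediate
15 | 2,6-bis(Arm-oxy)-4-[(triisopropylsilyl)oxy]phenol | CC(C)[Si](Oc1cc(Oc2c(OC)cc(Oc3c(OC)cc(OC)cc3OC)c(-c3c(OC)cc(OC)cc3OC)c2OC)c(O)c(Oc2c(OC)cc(Oc3c(OC)cc(OC)cc3OC)c(-c3c(OC)cc(OC)cc3OC)c2OC)c1)(C(C)C)C(C)C | intermediate
16 | 2-chloro-1,3-dimethoxybenzene | COc1cccc(OC)c1Cl | starting material
17 | 2-(4-chloro-3,5-dimethoxyphenyl)-4,4,5,5-tetramethyl-1,3,2-dioxaborolane | COc1cc(B2OC(C)(C)C(C)(C)O2)cc(OC)c1Cl | intermediate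
18 | (4-chloro-3,5-dimethoxyphenyl)boronic acid | COc1cc(B(O)O)cc(OC)c1Cl | intermediate
19 | [3,5-bis(Arm-oxy)-4-(4-chloro-3,5-dimethoxyphenoxy)phenoxy]triisopropylsilane | CC(C)[Si](Oc1cc(Oc2c(OC)cc(Oc3c(OC)cc(OC)cc3OC)c(-c3c(OC)cc(OC)cc3OC)c2OC)c(Oc2cc(OC)c(Cl)c(OC)c2)c(Oc2c(OC)cc(Oc3c(OC)cc(OC)cc3OC)c(-c3c(OC)cc(OC)cc3OC)c2OC)c1)(C(C)C)C(C)C | intermediate
20 | 3,5-bis(Arm-oxy)-4-(4-chloro-3,5-dimethoxyphenoxy)phenol | Oc1cc(Oc2c(OC)cc(Oc3c(OC)cc(OC)cc3OC)c(-c3c(OC)cc(OC)cc3OC)c2OC)c(Oc2cc(OC)c(Cl)c(OC)c2)c(Oc2c(OC)cc(Oc3c(OC)cc(OC)cc3OC)c(-c3c(OC)cc(OC)cc3OC)c2OC)c1 | intermediate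
21 | 3,5-bis[2,6-dihydroxy-3-(2,4,6-trihydroxyphenyl)-4-(2,4,6-trihydroxyphenoxy)phenoxy]-4-(4-chloro-3,5-dihydroxyphenoxy)phenol (CNP0275555.0) | Oc1cc(O)c(Oc2cc(O)c(Oc3cc(O)cc(Oc4c(O)cc(Oc5c(O)cc(O)cc5O)c(-c5c(O)cc(O)cc5O)c4O)c3Oc3cc(O)c(Cl)c(O)c3)c(O)c2-c2c(O)cc(O)cc2O)c(O)c1 | target

**Step count and risks**

Total step count: 13. Longest linear sequence: 12 steps (steps 1–9 and 11–13); step 10 is the side branch.

Risk 1, step 7. The aryloxide may add to the unsubstituted C3/C5 carbons of the quinone (conjugate addition and re-oxidation with chlorine retained). It may also transfer an electron to the quinone, after which the arm radical decomposes with loss of ring A. The fallback replaces the quinone by a nitro-activated arene and sets out from 9. Two equivalents of 9 with Cs2CO3 in DMF at 60 °C displace both fluorides of 1,3-difluoro-5-methoxy-2-nitrobenzene by nucleophilic aromatic substitution, through 1-(Arm-oxy)-3-fluoro-5-methoxy-2-nitrobenzene F1 (not isolated) to 1,3-bis(Arm-oxy)-5-methoxy-2-nitrobenzene F2. Hydrogenation (H2, Pd/C, EtOAc) should give 2,6-bis(Arm-oxy)-4-methoxyaniline F3. Diazotisation (NaNO2, aq. H2SO4/THF, 0 °C) gives 2,6-bis(Arm-oxy)-4-methoxybenzenediazonium hydrogensulfate F4, which is hydrolysed in the same flask (Cu2O, Cu(NO3)2, H2O) to 2,6-bis(Arm-oxy)-4-methoxyphenol F5. F5 takes the place of 15 in the coupling with 18 under the conditions of step 11 and gives 1,3-bis(Arm-oxy)-2-(4-chloro-3,5-dimethoxyphenoxy)-5-methoxybenzene F6. BBr3 as in step 13 then cleaves all nineteen methyl ethers, and the fallback comes back to the route at 21.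

Risk 2, step 11. Bond formation at the phenol oxygen buried between two aryloxy groups may be so slow that the boronic acid is consumed by protodeboronation and homocoupling. Meanwhile divalent copper and air may oxidise the electron-rich silyloxyphenol to the quinone with loss of the silyl group. The fallback is a metal-free arylation with a diaryliodonium salt and sets out from 18 and 15. Iododeboronation of 18 (N-iodosuccinimide, MeCN, 80 °C) gives 2-chloro-5-iodo-1,3-dimethoxybenzene F7. Oxidation with mCPBA and TsOH·H2O in MeCN gives 2-chloro-5-[hydroxy(tosyloxy)iodo]-1,3-dimethoxybenzene F8 (not isolated), which is trapped by 1,3,5-trimethoxybenzene as (4-chloro-3,5-dimethoxyphenyl)(2,4,6-trimethoxyphenyl)iodonium 4-methylbenzenesulfonate F9. 15 and F9 are combined with KOt-Bu in THF at 0 °C to rt; the less electron-rich aryl group of the trivalent iodine centre is transferred to oxygen and 2-iodo-1,3,5-trimethoxybenzene leaves. The fallback comes back to the route at 19.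

Risk 3, step 5. Protodeboronation of the di-ortho-methoxy boronic acid under aqueous base may outpace transmetalation to the crowded arylpalladium bromide, and reductive loss of bromine from 6 may compete. The fallback is a Negishi coupling, which needs neither base nor water, and sets out from 6. 1,3,5-Trimethoxybenzene is lithiated (n-BuLi, THF, 0 °C) to 2,4,6-trimethoxyphenyllithium F10 and transmetalated with ZnCl2 to (2,4,6-trimethoxyphenyl)zinc chloride F11. F11 is coupled with 6 using Pd2(dba)3 and RuPhos in THF/NMP at 70 °C, and the fallback comes back to the route at 8.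

**Further compounds**

F1 | step 7 | 1-(Arm-oxy)-3-fluoro-5-methoxy-2-nitrobenzene | COc1cc(F)c([N+](=O)[O-])c(Oc2c(OC)cc(Oc3c(OC)cc(OC)cc3OC)c(-c3c(OC)cc(OC)cc3OC)c2OC)c1
F2 | step 7 | 1,3-bis(Arm-oxy)-5-methoxy-2-nitrobenzene | COc1cc(Oc2c(OC)cc(Oc3c(OC)cc(OC)cc3OC)c(-c3c(OC)cc(OC)cc3OC)c2OC)c([N+](=O)[O-])c(Oc2c(OC)cc(Oc3c(OC)cc(OC)cc3OC)c(-c3c(OC)cc(OC)cc3OC)c2OC)c1
F3 | step 7 | 2,6-bis(Arm-oxy)-4-methoxyaniline | COc1cc(Oc2c(OC)cc(Oc3c(OC)cc(OC)cc3OC)c(-c3c(OC)cc(OC)cc3OC)c2OC)c(N)c(Oc2c(OC)cc(Oc3c(OC)cc(OC)cc3OC)c(-c3c(OC)cc(OC)cc3OC)c2OC)c1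
F4 | step 7 | 2,6-bis(Arm-oxy)-4-methoxybenzenediazonium hydrogensulfate | COc1cc(Oc2c(OC)cc(Oc3c(OC)cc(OC)cc3OC)c(-c3c(OC)cc(OC)cc3OC)c2OC)c([N+]#N)c(Oc2c(OC)cc(Oc3c(OC)cc(OC)cc3OC)c(-c3c(OC)cc(OC)cc3OC)c2OC)c1.OS(=O)(=O)[O-]
F5 | step 7 | 2,6-bis(Arm-oxy)-4-methoxyphenol | COc1cc(Oc2c(OC)cc(Oc3c(OC)cc(OC)cc3OC)c(-c3c(OC)cc(OC)cc3OC)c2OC)c(O)c(Oc2c(OC)cc(Oc3c(OC)cc(OC)cc3OC)c(-c3c(OC)cc(OC)cc3OC)c2OC)c1
F6 | step 7 | 1,3-bis(Arm-oxy)-2-(4-chloro-3,5-dimethoxyphenoxy)-5-methoxybenzene | COc1cc(Oc2c(OC)cc(Oc3c(OC)cc(OC)cc3OC)c(-c3c(OC)cc(OC)cc3OC)c2OC)c(Oc2cc(OC)c(Cl)c(OC)c2)c(Oc2c(OC)cc(Oc3c(OC)cc(OC)cc3OC)c(-c3c(OC)cc(OC)cc3OC)c2OC)c1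
F7 | step 11 | 2-chloro-5-iodo-1,3-dimethoxybenzene | COc1cc(I)cc(OC)c1Cl
F8 | step 11 | 2-chloro-5-[hydroxy(tosyloxy)iodo]-1,3-dimethoxybenzene | COc1cc(I(O)OS(=O)(=O)c2ccc(C)cc2)cc(OC)c1Cl
F9 | step 11 | (4-chloro-3,5-dimethoxyphenyl)(2,4,6-trimethoxyphenyl)iodonium 4-methylbenzenesulfonate | COc1cc(OC)c([I+]c2cc(OC)c(Cl)c(OC)c2)c(OC)c1.Cc1ccc(S(=O)(=O)[O-])cc1
F10 | step 5 | 2,4,6-trimethoxyphenyllithium | [Li]c1c(OC)cc(OC)cc1OC
F11 | step 5 | (2,4,6-trimethoxyphenyl)zinc chloride | Cl[Zn]c1c(OC)cc(OC)cc1OC
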